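**Plan**

1. Retrosynthesis: the two 4-hydroxybenzoate ester C–O bonds are cut first, then the C5–alkenyl C–C bond, then the O1–C2 bond of the dihydrofuran, and last the C2–C3 bond. This leads back to a ring B arylacetic acid (from 5-bromo-2-hydroxy-3-methoxybenzaldehyde) and a syringyl benzyl bromide (from syringaldehyde).
2. Enabling feature: C2 bears a 4-hydroxy-3,5-dimethoxyphenyl ring (ring A), so C2 is the para-benzylic carbon of a very electron-rich phenol and can be raised to a para-quinone methide. O1 is the phenol oxygen of the benzo ring (ring B), held ortho to C3 and so placed to close a five-membered ring on C2.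
3. Forward: the open chain is joined first (C2–C3 by enolate alkylation), the only new ring (the dihydrofuran) then closes by oxidation and O1–C2 bond formation, the three-carbon side chain is attached at C5–Br by cross-coupling, and both esters are made last.
4. Stereochemistry: C3 comes from an alkylation controlled by (R)-4-benzyloxazolidin-2-one, C2 from substrate control in the ring closure (trans to the C3 substituent), and the E-alkene from the alkenylboronate.

Key step: step 13

Remark: the target is read as the (2S,3R) isomer, in which the C2 aryl and C3 acyloxymethyl groups are trans; compounds 1, 6, 9, 20 and 23 are taken as purchased.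

**Route**

Step 1
Reactants: 1 5-bromo-2-hydroxy-3-methoxybenzaldehyde
Product: 2 2-(allyloxy)-5-bromo-3-methoxybenzaldehyde
Conditions: allyl bromide, K2CO3, DMF, rt
Reagents that add atoms: allyl bromide, C=CCBr
Why: Williamson ether synthesis, in which the phenoxide of the salicylaldehyde is alkylated by the reactive allylic bromide; allyl is chosen because it survives strong base and hydride and is later removed without touching the aryl bromide.

Step 2
Reactants: 2 2-(allyloxy)-5-bromo-3-methoxybenzaldehyde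
Product: 3 2-(allyloxy)-5-bromo-1-methoxy-3-(2-methoxyethenyl)benzene (E/Z mixture)
Conditions: Ph3P(CH2OMe)Cl, KOtBu, THF, 0 °C → rt
Reagents that add atoms: (methoxymethyl)triphenylphosphonium chloride, COC[P+](c1ccccc1)(c1ccccc1)c1ccccc1.[Cl-]
Why: Wittig methoxymethylenation of an unhindered aryl aldehyde with the non-stabilised ylide gives the enol ether as a masked homologous aldehyde, and its alkene geometry is of no consequence.

Step 3
Reactants: 3 2-(allyloxy)-5-bromo-1-methoxy-3-(2-methoxyethenyl)benzene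
Product: 4 2-[2-(allyloxy)-5-bromo-3-methoxyphenyl]acetaldehyde
Conditions: 2 M HCl (aq), THF, 50 °C
Reagents that add atoms: water, O
Why: Acid-catalysed enol ether hydrolysis, in which C-protonation gives an oxocarbenium ion that water converts through the hemiacetal into the aldehyde, while the allyl aryl ether and aryl bromide are inert to dilute acid at this temperature.

Step 4
Reactants: 4 2-[2-(allyloxy)-5-bromo-3-methoxyphenyl]acetaldehyde
Product: 5 2-[2-(allyloxy)-5-bromo-3-methoxyphenyl]acetic acid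
Conditions: NaClO2, NaH2PO4, 2-methyl-2-butene, t-BuOH/H2O, 0 °C → rt
Reagents that add atoms: sodium chlorite, [Na+].[O-]Cl=O
Why: Pinnick oxidation, in which chlorous acid oxidises only the aldehyde and 2-methyl-2-butene traps the hypochlorous acid formed, so that neither the allyl ether nor the electron-rich ring is chlorinated.

Step 5
Reactants: 5 2-[2-(allyloxy)-5-bromo-3-methoxyphenyl]acetic acid; 6 (R)-4-benzyloxazolidin-2-one
Product: 8 (4R)-3-{2-[2-(allyloxy)-5-bromo-3-methoxyphenyl]acetyl}-4-benzyl-1,3-oxazolidin-2-one, via mixed pivalic anhydride 7 (not isolated)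
Conditions: PivCl, Et3N, THF, −20 °C; then 6, LiCl, −20 °C → rt
Reagents that add atoms: none
Why: N-acylation through a mixed anhydride, in which the LiCl-activated oxazolidinone attacks the less hindered arylacetyl carbonyl of 7 and no strong base is needed on an arylacetic acid derivative.

Step 6
Reactants: 9 syringaldehyde (4-hydroxy-3,5-dimethoxybenzaldehyde)
Product: 10 4-(allyloxy)-3,5-dimethoxybenzaldehyde
Conditions: allyl bromide, K2CO3, DMF, 50 °C
Reagents that add atoms: allyl bromide, C=CCBr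
Why: Williamson ether synthesis on the hindered but acidic syringyl phenol, giving the same protecting group as on ring B so that both can later be removed in one operation.

Step 7
Reactants: 10 4-(allyloxy)-3,5-dimethoxybenzaldehyde
Product: 11 [4-(allyloxy)-3,5-dimethoxyphenyl]methanol
Conditions: NaBH4, MeOH, 0 °C
Reagents that add atoms: none
Why: Borohydride reduction of an aryl aldehyde to the benzylic alcohol, which leaves the allyl ether untouched.

Step 8
Reactants: 11 [4-(allyloxy)-3,5-dimethoxyphenyl]methanol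
Product: 12 2-(allyloxy)-5-(bromomethyl)-1,3-dimethoxybenzene
Conditions: PBr3, Et2O, 0 °C
Reagents that add atoms: phosphorus tribromide, BrP(Br)Br
Why: Bromination of a benzylic alcohol through its phosphite ester with bromide displacement; the electron-rich benzylic bromide is to be used promptly in step 9.

Step 9
Reactants: 8 (4R)-3-{2-[2-(allyloxy)-5-bromo-3-methoxyphenyl]acetyl}-4-benzyl-1,3-oxazolidin-2-one; 12 2-(allyloxy)-5-(bromomethyl)-1,3-dimethoxybenzene
Product: 14 (4R)-3-{(2R)-2-[2-(allyloxy)-5-bromo-3-methoxyphenyl]-3-[4-(allyloxy)-3,5-dimethoxyphenyl]propanoyl}-4-benzyl-1,3-oxazolidin-2-one, via sodium Z-enolate 13 (not isolated)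
Conditions: NaN(SiMe3)2, THF, −78 °C; then 12, −78 → −40 °C; AcOH quench
Reagents that add atoms: none
Why: Evans asymmetric alkylation, in which the sodium-chelated Z-enolate 13 is shielded on one face by the benzyl group of the (R)-auxiliary and the benzylic bromide enters from the other, which should set the new α-centre (the later C3) as (R).

Step 10
Reactants: 14 (4R)-3-{(2R)-2-[2-(allyloxy)-5-bromo-3-methoxyphenyl]-3-[4-(allyloxy)-3,5-dimethoxyphenyl]propanoyl}-4-benzyl-1,3-oxazolidin-2-one
Product: 15 (R)-2-[2-(allyloxy)-5-bromo-3-methoxyphenyl]-3-[4-(allyloxy)-3,5-dimethoxyphenyl]propan-1-ol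
Conditions: LiBH4, MeOH (1 equiv), THF, 0 °C
Reagents that add atoms: none
Why: Reductive cleavage of the N-acyl oxazolidinone, in which hydride attacks the exocyclic carbonyl without enolisation, so the α-aryl centre should not epimerise and the auxiliary is released intact.

Step 11
Reactants: 15 (R)-2-[2-(allyloxy)-5-bromo-3-methoxyphenyl]-3-[4-(allyloxy)-3,5-dimethoxyphenyl]propan-1-ol
Product: 16 (R)-{2-[2-(allyloxy)-5-bromo-3-methoxyphenyl]-3-[4-(allyloxy)-3,5-dimethoxyphenyl]propoxy}(tert-butyl)dimethylsilane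
Conditions: TBSCl, imidazole, DMF, rt
Reagents that add atoms: tert-butyldimethylsilyl chloride, CC(C)(C)[Si](C)(C)Cl
Why: Imidazole-promoted silylation of the primary alcohol, which masks the only other hydroxyl before the oxidation and keeps the later intermediates soluble in non-polar solvents.

Step 12
Reactants: 16 (R)-{2-[2-(allyloxy)-5-bromo-3-methoxyphenyl]-3-[4-(allyloxy)-3,5-dimethoxyphenyl]propoxy}(tert-butyl)dimethylsilane
Product: 17 (R)-4-bromo-2-{1-[(tert-butyldimethylsilyl)oxy]-3-(4-hydroxy-3,5-dimethoxyphenyl)propan-2-yl}-6-methoxyphenol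
Conditions: Pd(PPh3)4 (5 mol %), morpholine, THF, rt
Reagents that add atoms: none
Why: Tsuji–Trost-type deallylation, in which zerovalent palladium ionises each allyl aryl ether to a π-allyl complex that morpholine intercepts; at room temperature the PPh3-ligated catalyst should not insert into the electron-rich aryl bromide or disturb the silyl ether.

Step 13
Reactants: 17 (R)-4-bromo-2-{1-[(tert-butyldimethylsilyl)oxy]-3-(4-hydroxy-3,5-dimethoxyphenyl)propan-2-yl}-6-methoxyphenol
Product: 19 4-[(2S,3R)-5-bromo-3-{[(tert-butyldimethylsilyl)oxy]methyl}-7-methoxy-2,3-dihydro-1-benzofuran-2-yl]-2,6-dimethoxyphenol, via para-quinone methide 18 (not isolated)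
Conditions: Ag2O (1.1 equiv), CH2Cl2, rt, dark
Reagents that add atoms: none
Why: Ag2O removes two electrons and two protons from the 4-alkyl-2,6-dimethoxyphenol, whose benzylic C–H (the future C2) is lost to give para-quinone methide 18; the ring B phenol oxygen then adds to the exocyclic carbon, and re-aromatisation of ring A drives formation of the O1–C2 bond. The closest known chemistry is the Ag2O oxidation of 4-alkyl-2,6-disubstituted phenols to para-quinone methides followed by intramolecular capture by a nucleophile, the same oxa-conjugate addition that closes the ring in the biosynthesis of 8–5' neolignans. The dihydrofuran closes in a 5-exo-trig mode, since the C=C bond attacked lies outside the new ring. C2 is set by substrate control from the auxiliary-derived C3 centre: the aryl group takes the side away from the silyloxymethyl group, and because the addition can reverse through 18 the more stable trans (2S,3R) isomer should accumulate. The step needs oxidation of ring A in preference to ring B, which is secured by two donor methoxy groups and a free para-benzylic C–H on ring A against a single methoxy group and a bromine-blocked para position on ring B. About one equivalent of oxidant is used so that the product phenol is not oxidised further to the benzofuran.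

Step 14
Reactants: 19 4-[(2S,3R)-5-bromo-3-{[(tert-butyldimethylsilyl)oxy]methyl}-7-methoxy-2,3-dihydro-1-benzofuran-2-yl]-2,6-dimethoxyphenol; 20 (E)-tert-butyldimethyl{[3-(4,4,5,5-tetramethyl-1,3,2-dioxaborolan-2-yl)prop-2-en-1-yl]oxy}silane
Product: 21 4-[(2S,3R)-3-{[(tert-butyldimethylsilyl)oxy]methyl}-5-{(E)-3-[(tert-butyldimethylsilyl)oxy]prop-1-en-1-yl}-7-methoxy-2,3-dihydro-1-benzofuran-2-yl]-2,6-dimethoxyphenol
Conditions: PdCl2(dppf) (5 mol %), K3PO4, 1,4-dioxane/H2O, 60 °C
Reagents that add atoms: none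
Why: Suzuki–Miyaura coupling, in which oxidative addition of zerovalent palladium to the C5–Br bond, transmetalation of the base-activated alkenylboronate and reductive elimination join the side chain with retention of the E geometry, the free phenol being tolerated under the mild aqueous base.

Step 15
Reactants: 21 4-[(2S,3R)-3-{[(tert-butyldimethylsilyl)oxy]methyl}-5-{(E)-3-[(tert-butyldimethylsilyl)oxy]prop-1-en-1-yl}-7-methoxy-2,3-dihydro-1-benzofuran-2-yl]-2,6-dimethoxyphenol
Product: 22 4-{(2S,3R)-3-(hydroxymethyl)-5-[(E)-3-hydroxyprop-1-en-1-yl]-7-methoxy-2,3-dihydro-1-benzofuran-2-yl}-2,6-dimethoxyphenol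
Conditions: Bu4NF, AcOH, THF, 0 °C → rt
Reagents that add atoms: none
Why: Fluoride-induced desilylation driven by the strong Si–F bond removes both alkyl silyl ethers at once, and the acetic acid buffer keeps the phenol and the benzylic ether at C2 away from strongly basic conditions.

Step 16
Reactants: 22 4-{(2S,3R)-3-(hydroxymethyl)-5-[(E)-3-hydroxyprop-1-en-1-yl]-7-methoxy-2,3-dihydro-1-benzofuran-2-yl}-2,6-dimethoxyphenol; 23 4-hydroxybenzoic acid (2.4 equiv)
Product: 24 quiquesetinerviusin B, [(2S,3R)-2-(4-hydroxy-3,5-dimethoxyphenyl)-5-{(E)-3-[(4-hydroxybenzoyl)oxy]prop-1-en-1-yl}-7-methoxy-2,3-dihydro-1-benzofuran-3-yl]methyl 4-hydroxybenzoate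
Conditions: PPh3, DIAD, THF, 0 °C → rt
Reagents that add atoms: none
Why: Mitsunobu esterification, in which the PPh3–DIAD betaine is protonated only by the carboxylic acid (far more acidic than any phenol present) and the two primary alcohols are displaced as alkoxyphosphonium ions by the carboxylate in SN2 fashion, so both esters should form without phenol protection and without affecting C2, C3 or the alkene geometry.

**Compound list**

1 | 5-bromo-2-hydroxy-3-methoxybenzaldehyde | COc1cc(Br)cc(C=O)c1O | starting material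
2 | 2-(allyloxy)-5-bromo-3-methoxybenzaldehyde | C=CCOc1c(OC)cc(Br)cc1C=O | intermediate
3 | 2-(allyloxy)-5-bromo-1-methoxy-3-(2-methoxyethenyl)benzene (E/Z mixture) | C=CCOc1c(OC)cc(Br)cc1C=COC | intermediate
4 | 2-[2-(allyloxy)-5-bromo-3-methoxyphenyl]acetaldehyde | C=CCOc1c(OC)cc(Br)cc1CC=O | intermediate
5 | 2-[2-(allyloxy)-5-bromo-3-methoxyphenyl]acetic acid | C=CCOc1c(OC)cc(Br)cc1CC(=O)O | intermediate
6 | (R)-4-benzyloxazolidin-2-one | O=C1N[C@H](Cc2ccccc2)CO1 | starting material
7 | 2-[2-(allyloxy)-5-bromo-3-methoxyphenyl]acetic pivalic anhydride | C=CCOc1c(OC)cc(Br)cc1CC(=O)OC(=O)C(C)(C)C | intermediate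
8 | (4R)-3-{2-[2-(allyloxy)-5-bromo-3-methoxyphenyl]acetyl}-4-benzyl-1,3-oxazolidin-2-one | C=CCOc1c(OC)cc(Br)cc1CC(=O)N1[C@H](Cc2ccccc2)COC1=O | intermediate
9 | syringaldehyde (4-hydroxy-3,5-dimethoxybenzaldehyde) | COc1cc(C=O)cc(OC)c1O | starting material
10 | 4-(allyloxy)-3,5-dimethoxybenzaldehyde | C=CCOc1c(OC)cc(C=O)cc1OC | intermediate
11 | [4-(allyloxy)-3,5-dimethoxyphenyl]methanol | C=CCOc1c(OC)cc(CO)cc1OC | intermediate
12 | 2-(allyloxy)-5-(bromomethyl)-1,3-dimethoxybenzene | C=CCOc1c(OC)cc(CBr)cc1OC | intermediate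
13 | sodium (Z)-enolate of imide 8 | C=CCOc1c(OC)cc(Br)cc1/C=C(\[O-])N1[C@H](Cc2ccccc2)COC1=O.[Na+] | intermediate
14 | (4R)-3-{(2R)-2-[2-(allyloxy)-5-bromo-3-methoxyphenyl]-3-[4-(allyloxy)-3,5-dimethoxyphenyl]propanoyl}-4-benzyl-1,3-oxazolidin-2-one | C=CCOc1c(OC)cc(Br)cc1[C@@H](Cc1cc(OC)c(OCC=C)c(OC)c1)C(=O)N1[C@H](Cc2ccccc2)COC1=O | intermediate
15 | (R)-2-[2-(allyloxy)-5-bromo-3-methoxyphenyl]-3-[4-(allyloxy)-3,5-dimethoxyphenyl]propan-1-ol | C=CCOc1c(OC)cc(Br)cc1[C@@H](Cc1cc(OC)c(OCC=C)c(OC)c1)CO | intermediate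
16 | (R)-{2-[2-(allyloxy)-5-bromo-3-methoxyphenyl]-3-[4-(allyloxy)-3,5-dimethoxyphenyl]propoxy}(tert-butyl)dimethylsilane | C=CCOc1c(OC)cc(Br)cc1[C@@H](Cc1cc(OC)c(OCC=C)c(OC)c1)CO[Si](C)(C)C(C)(C)C | intermediate
17 | (R)-4-bromo-2-{1-[(tert-butyldimethylsilyl)oxy]-3-(4-hydroxy-3,5-dimethoxyphenyl)propan-2-yl}-6-methoxyphenol | COc1cc(C[C@@H](CO[Si](C)(C)C(C)(C)C)c2cc(Br)cc(OC)c2O)cc(OC)c1O | intermediate
18 | 4-{(R)-2-(5-bromo-2-hydroxy-3-methoxyphenyl)-3-[(tert-butyldimethylsilyl)oxy]propylidene}-2,6-dimethoxycyclohexa-2,5-dien-1-one (para-quinone methide) | COC1=CC(=C[C@@H](CO[Si](C)(C)C(C)(C)C)c2cc(Br)cc(OC)c2O)C=C(OC)C1=O | intermediate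
19 | 4-[(2S,3R)-5-bromo-3-{[(tert-butyldimethylsilyl)oxy]methyl}-7-methoxy-2,3-dihydro-1-benzofuran-2-yl]-2,6-dimethoxyphenol | COc1cc([C@H]2Oc3c(OC)cc(Br)cc3[C@@H]2CO[Si](C)(C)C(C)(C)C)cc(OC)c1O | intermediate
20 | (E)-tert-butyldimethyl{[3-(4,4,5,5-tetramethyl-1,3,2-dioxaborolan-2-yl)prop-2-en-1-yl]oxy}silane | CC(C)(C)[Si](C)(C)OC/C=C/B1OC(C)(C)C(C)(C)O1 | starting material
21 | 4-[(2S,3R)-3-{[(tert-butyldimethylsilyl)oxy]methyl}-5-{(E)-3-[(tert-butyldimethylsilyl)oxy]prop-1-en-1-yl}-7-methoxy-2,3-dihydro-1-benzofuran-2-yl]-2,6-dimethoxyphenol | COc1cc([C@H]2Oc3c(OC)cc(/C=C/CO[Si](C)(C)C(C)(C)C)cc3[C@@H]2CO[Si](C)(C)C(C)(C)C)cc(OC)c1O | intermediate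
22 | 4-{(2S,3R)-3-(hydroxymethyl)-5-[(E)-3-hydroxyprop-1-en-1-yl]-7-methoxy-2,3-dihydro-1-benzofuran-2-yl}-2,6-dimethoxyphenol | COc1cc([C@H]2Oc3c(OC)cc(/C=C/CO)cc3[C@@H]2CO)cc(OC)c1O | intermediate
23 | 4-hydroxybenzoic acid | O=C(O)c1ccc(O)cc1 | starting material
24 | quiquesetinerviusin B, [(2S,3R)-2-(4-hydroxy-3,5-dimethoxyphenyl)-5-{(E)-3-[(4-hydroxybenzoyl)oxy]prop-1-en-1-yl}-7-methoxy-2,3-dihydro-1-benzofuran-3-yl]methyl 4-hydroxybenzoate | COc1cc([C@H]2Oc3c(OC)cc(/C=C/COC(=O)c4ccc(O)cc4)cc3[C@@H]2COC(=O)c2ccc(O)cc2)cc(OC)c1O | target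

**Step count and risks**

Total step count: 16. Longest linear sequence: 13 steps (steps 1–5, then 9–16); steps 6–8 form the side branch to bromide 12.

Steps most likely to fail:

Step 13 (key step). What may go wrong: oxidation running on past the dihydrofuran to the aromatic benzofuran, oxidation starting at the ring B phenol, or tautomerisation of the quinone methide to a stilbene with loss of the C3 configuration. The fallback sets out from 5 and comes back at 19, and reaches the same quinone methide by dehydration of a benzylic alcohol in place of oxidation. Acid 5 would be coupled as in step 5 (through anhydride 7) with (S)-4-benzyloxazolidin-2-one to give (4S)-3-{2-[2-(allyloxy)-5-bromo-3-methoxyphenyl]acetyl}-4-benzyl-1,3-oxazolidin-2-one F1. The enantiomeric auxiliary is needed because the boron aldol uses the enolate face opposite to the one used in the alkylation. Enolisation with Bu2BOTf/i-Pr2NEt and addition to aldehyde 10 (Evans syn aldol, CH2Cl2, −78 → 0 °C) should give (4S)-3-{(2S,3S)-2-[2-(allyloxy)-5-bromo-3-methoxyphenyl]-3-[4-(allyloxy)-3,5-dimethoxyphenyl]-3-hydroxypropanoyl}-4-benzyl-1,3-oxazolidin-2-one F2. LiBH4 reduction should then give (1S,2R)-2-[2-(allyloxy)-5-bromo-3-methoxyphenyl]-1-[4-(allyloxy)-3,5-dimethoxyphenyl]propane-1,3-diol F3. TBSCl/imidazole at 0 °C should silylate only the primary hydroxyl, giving (1S,2R)-2-[2-(allyloxy)-5-bromo-3-methoxyphenyl]-1-[4-(allyloxy)-3,5-dimethoxyphenyl]-3-[(tert-butyldimethylsilyl)oxy]propan-1-ol F4. Pd(PPh3)4/morpholine would free both phenols to give 4-bromo-2-{(1S,2R)-3-[(tert-butyldimethylsilyl)oxy]-1-hydroxy-1-(4-hydroxy-3,5-dimethoxyphenyl)propan-2-yl}-6-methoxyphenol F5. Catalytic TsOH in CH2Cl2 at 0 °C should ionise the para-hydroxybenzylic alcohol of F5 to quinone methide 18 with no oxidant present, and 18 closes to 19 as before; the carbinol configuration is lost in this step and does not matter.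

Step 16. What may go wrong: acylation or alkylation at phenolic oxygens during the double Mitsunobu reaction (oligo-ester formation), or allylic transposition while the cinnamyl-type alcohol is activated. The fallback sets out from 21 and comes back at 24, and keeps every phenol masked as an acetate during ester formation. Ac2O/pyridine should convert 21 into 4-[(2S,3R)-3-{[(tert-butyldimethylsilyl)oxy]methyl}-5-{(E)-3-[(tert-butyldimethylsilyl)oxy]prop-1-en-1-yl}-7-methoxy-2,3-dihydro-1-benzofuran-2-yl]-2,6-dimethoxyphenyl acetate F6. HF·pyridine in THF/pyridine removes both alkyl silyl ethers and leaves the aryl acetate, giving 4-{(2S,3R)-3-(hydroxymethyl)-5-[(E)-3-hydroxyprop-1-en-1-yl]-7-methoxy-2,3-dihydro-1-benzofuran-2-yl}-2,6-dimethoxyphenyl acetate F7. Steglich esterification with purchased 4-acetoxybenzoic acid (EDC·HCl, DMAP, CH2Cl2) should give [(2S,3R)-2-(4-acetoxy-3,5-dimethoxyphenyl)-5-{(E)-3-[(4-acetoxybenzoyl)oxy]prop-1-en-1-yl}-7-methoxy-2,3-dihydro-1-benzofuran-3-yl]methyl 4-acetoxybenzoate F8. Pyrrolidine in CH2Cl2 at rt should then cleave the three phenolic acetates by aminolysis much faster than the two alkyl benzoates, giving 24.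

Step 14. What may go wrong: base-induced opening of the dihydrofuran through the ring A phenoxide (retro-oxa-Michael reaction) with erosion of the C2/C3 stereochemistry at elevated temperature, or protodeboronation of the alkenylboronate before coupling. The fallback sets out from 19 and comes back at 22, and builds the side chain by a Heck reaction and reduction without aqueous inorganic base. Heck coupling of 19 with methyl acrylate (Pd(OAc)2, P(o-tol)3, Et3N, DMF, 100 °C) should give methyl (E)-3-[(2S,3R)-3-{[(tert-butyldimethylsilyl)oxy]methyl}-2-(4-hydroxy-3,5-dimethoxyphenyl)-7-methoxy-2,3-dihydro-1-benzofuran-5-yl]prop-2-enoate F9. Reduction with i-Bu2AlH in CH2Cl2 at −78 °C should give 4-{(2S,3R)-3-{[(tert-butyldimethylsilyl)oxy]methyl}-5-[(E)-3-hydroxyprop-1-en-1-yl]-7-methoxy-2,3-dihydro-1-benzofuran-2-yl}-2,6-dimethoxyphenol F10. Desilylation of F10 under the conditions of step 15 gives 22.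

**Further compounds**

F1 | step 13 | (4S)-3-{2-[2-(allyloxy)-5-bromo-3-methoxyphenyl]acetyl}-4-benzyl-1,3-oxazolidin-2-one | C=CCOc1c(OC)cc(Br)cc1CC(=O)N1[C@@H](Cc2ccccc2)COC1=O
F2 | step 13 | (4S)-3-{(2S,3S)-2-[2-(allyloxy)-5-bromo-3-methoxyphenyl]-3-[4-(allyloxy)-3,5-dimethoxyphenyl]-3-hydroxypropanoyl}-4-benzyl-1,3-oxazolidin-2-one | C=CCOc1c(OC)cc(Br)cc1[C@@H]([C@H](O)c1cc(OC)c(OCC=C)c(OC)c1)C(=O)N1[C@@H](Cc2ccccc2)COC1=O
F3 | step 13 | (1S,2R)-2-[2-(allyloxy)-5-bromo-3-methoxyphenyl]-1-[4-(allyloxy)-3,5-dimethoxyphenyl]propane-1,3-diol | C=CCOc1c(OC)cc(Br)cc1[C@@H]([C@H](O)c1cc(OC)c(OCC=C)c(OC)c1)CO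
F4 | step 13 | (1S,2R)-2-[2-(allyloxy)-5-bromo-3-methoxyphenyl]-1-[4-(allyloxy)-3,5-dimethoxyphenyl]-3-[(tert-butyldimethylsilyl)oxy]propan-1-ol | C=CCOc1c(OC)cc(Br)cc1[C@@H]([C@H](O)c1cc(OC)c(OCC=C)c(OC)c1)CO[Si](C)(C)C(C)(C)C
F5 | step 13 | 4-bromo-2-{(1S,2R)-3-[(tert-butyldimethylsilyl)oxy]-1-hydroxy-1-(4-hydroxy-3,5-dimethoxyphenyl)propan-2-yl}-6-methoxyphenol | Oc1c(OC)cc(Br)cc1[C@@H]([C@H](O)c1cc(OC)c(O)c(OC)c1)CO[Si](C)(C)C(C)(C)C
F6 | step 16 | 4-[(2S,3R)-3-{[(tert-butyldimethylsilyl)oxy]methyl}-5-{(E)-3-[(tert-butyldimethylsilyl)oxy]prop-1-en-1-yl}-7-methoxy-2,3-dihydro-1-benzofuran-2-yl]-2,6-dimethoxyphenyl acetate | COc1cc([C@H]2Oc3c(OC)cc(/C=C/CO[Si](C)(C)C(C)(C)C)cc3[C@@H]2CO[Si](C)(C)C(C)(C)C)cc(OC)c1OC(C)=O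
F7 | step 16 | 4-{(2S,3R)-3-(hydroxymethyl)-5-[(E)-3-hydroxyprop-1-en-1-yl]-7-methoxy-2,3-dihydro-1-benzofuran-2-yl}-2,6-dimethoxyphenyl acetate | COc1cc([C@H]2Oc3c(OC)cc(/C=C/CO)cc3[C@@H]2CO)cc(OC)c1OC(C)=O
F8 | step 16 | [(2S,3R)-2-(4-acetoxy-3,5-dimethoxyphenyl)-5-{(E)-3-[(4-acetoxybenzoyl)oxy]prop-1-en-1-yl}-7-methoxy-2,3-dihydro-1-benzofuran-3-yl]methyl 4-acetoxybenzoate | COc1cc([C@H]2Oc3c(OC)cc(/C=C/COC(=O)c4ccc(OC(C)=O)cc4)cc3[C@@H]2COC(=O)c2ccc(OC(C)=O)cc2)cc(OC)c1OC(C)=O
F9 | step 14 | methyl (E)-3-[(2S,3R)-3-{[(tert-butyldimethylsilyl)oxy]methyl}-2-(4-hydroxy-3,5-dimethoxyphenyl)-7-methoxy-2,3-dihydro-1-benzofuran-5-yl]prop-2-enoate | COc1cc([C@H]2Oc3c(OC)cc(/C=C/C(=O)OC)cc3[C@@H]2CO[Si](C)(C)C(C)(C)C)cc(OC)c1O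
F10 | step 14 | 4-{(2S,3R)-3-{[(tert-butyldimethylsilyl)oxy]methyl}-5-[(E)-3-hydroxyprop-1-en-1-yl]-7-methoxy-2,3-dihydro-1-benzofuran-2-yl}-2,6-dimethoxyphenol | COc1cc([C@H]2Oc3c(OC)cc(/C=C/CO)cc3[C@@H]2CO[Si](C)(C)C(C)(C)C)cc(OC)c1O
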